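Octalin numbering: C1 carries the dienoic acid chain, C2 the butenyl group, C3(Me)=C4, C4a and C8a are the fusion atoms, C7 carries the sulfate, C8 a methyl group. Ring A = C1–C4, C4a, C8a; ring B = C4a–C8a.
Enabling feature: ring A is a cyclohexene whose alkene C3=C4 is bonded directly to fusion atom C4a. C1–C2 and C4a–C8a are therefore the two σ-bonds of one [4+2] pairing (diene C4a=C4–C3=C2, dienophile C8a=C1), and C5–C8 of ring B is the four-carbon link between them.
Cuts, in retrosynthetic order: the S–O bond at C7 and the ester; the first alkene of the C1 side chain (Horner–Wadsworth–Emmons); C1–C2 and C4a–C8a together (intramolecular Diels–Alder); C4a=C4 (Z-Wittig); C8a=C1 (cross-metathesis); C7–C8 (crotylboration); C3=C2 (Wittig).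
Forward: a C4a–C1 fragment with its enal masked as an acetal is joined to a C4–C2/butenyl dienal and the enal is unmasked. Rings A and B then form in one operation, and the side chain and the sulfate follow.
Stereochemistry: C7 and C8 come from a phosphoric-acid-catalysed anti crotylboration. C1, C2, C4a and C8a are relayed from the 2E, 8Z and 10E alkene geometries through the cycloaddition, whose absolute face is fixed by a (2R,5R)-imidazolidinone acting in the same sense as C7/C8.
Ordering: the enal carbons are put in by metathesis before any diene exists, because a ruthenium alkylidene at C8a would otherwise ring-close onto C4a=C4.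

Key step: step 9

Remark: the target is written as the free hydrogen sulfate and free carboxylic acid, so the route is taken to end with a cold acidification; for storage a salt would be preferred.

Step 1
Reactants: 1 (E)-2-methylbut-2-enal (tiglic aldehyde); 2 2-(triphenyl-λ5-phosphanylidene)propanal
Product: 3 (2E,4E)-2,4-dimethylhexa-2,4-dienal
Conditions: 1 in excess, toluene, 110 °C
Reagents that add atoms: none
Why: A Wittig olefination with a stabilised formyl ylide is reliably E-selective for the new C3=C2 alkene, leaves the E-butenyl alkene of 1 alone, and over-extension is held back because 3 is more conjugated and less electrophilic than 1, which is kept in excess.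

Step 2
Reactants: 4 methyl 4-chlorobutanoate
Product: 5 4-chlorobutanal
Conditions: diisobutylaluminium hydride (1.05 equiv), CH2Cl2, −78 °C; aq. potassium sodium tartrate
Reagents that add atoms: none
Why: Partial reduction of an ester with one equivalent of diisobutylaluminium hydride at −78 °C is a standard route to the aldehyde and does not touch a primary alkyl chloride.

Step 3
Reactants: 5 4-chlorobutanal; 6 (E)-crotylboronic acid pinacol ester
Product: 8 (3R,4S)-7-chloro-3-methylhept-1-en-4-ol, via pinacol borate 7 (not isolated)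
Conditions: (R)-TRIP [(R)-3,3'-bis(2,4,6-triisopropylphenyl)-1,1'-binaphthyl-2,2'-diyl hydrogen phosphate, 5 mol%], 4 Å MS, toluene, −30 °C; aqueous work-up
Reagents that add atoms: none
Why: In this chiral-phosphoric-acid-catalysed crotylboration the closed chair (Zimmerman–Traxler) transition state turns the E geometry of 6 into the anti C7/C8 relationship, while (R)-TRIP bound to the boronate should steer the transfer to the Re face of 5 and so set C7 as S and C8 as R, the borate 7 being cleaved on work-up.

Step 4
Reactants: 8 (3R,4S)-7-chloro-3-methylhept-1-en-4-ol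
Product: 9 tert-butyl{[(3R,4S)-7-chloro-3-methylhept-1-en-4-yl]oxy}dimethylsilane
Conditions: TBSOTf, 2,6-lutidine, CH2Cl2, −78 → 0 °C
Reagents that add atoms: tert-butyldimethylsilyl trifluoromethanesulfonate CC(C)(C)[Si](C)(C)OS(=O)(=O)C(F)(F)F
Why: Silylation with the triflate and a hindered pyridine base is fast even for a flanked secondary alcohol, outruns any ring closure of the alcohol onto the chloride, and does not affect C7 or C8.

Step 5
Reactants: 9 tert-butyl{[(3R,4S)-7-chloro-3-methylhept-1-en-4-yl]oxy}dimethylsilane; 10 3,3-diethoxyprop-1-ene (acrolein diethyl acetal)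
Product: 11 (2E,4R,5S)-5-(tert-butyldimethylsilyloxy)-8-chloro-1,1-diethoxy-4-methyloct-2-ene
Conditions: 10 (4 equiv), second-generation Hoveyda–Grubbs catalyst (5 mol%), CH2Cl2, 40 °C; Et3N-washed silica
Reagents that add atoms: none
Why: Olefin cross-metathesis between an allylically branched terminal alkene that homodimerises slowly and an excess of an acrolein acetal is a known, E-selective pairing, and it is placed here, before any diene exists, because a ruthenium alkylidene at C8a would otherwise ring-close onto C4a=C4 to a cyclohexene.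

Step 6
Reactants: 11 (2E,4R,5S)-5-(tert-butyldimethylsilyloxy)-8-chloro-1,1-diethoxy-4-methyloct-2-ene
Product: 13 [(4S,5R,6E)-4-(tert-butyldimethylsilyloxy)-8,8-diethoxy-5-methyloct-6-en-1-yl]triphenylphosphonium iodide, via primary iodide 12 (not isolated)
Conditions: NaI, PPh3, ethyldiisopropylamine (0.3 equiv), MeCN, 82 °C
Reagents that add atoms: sodium iodide [Na+].[I-]; triphenylphosphine c1ccc(cc1)P(c1ccccc1)c1ccccc1
Why: A Finkelstein exchange driven by precipitation of NaCl feeds the SN2 quaternisation of PPh3 at the unhindered C4a carbon, and the amine buffer keeps traces of HI away from the acetal and the silyl ether.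

Step 7
Reactants: 13 [(4S,5R,6E)-4-(tert-butyldimethylsilyloxy)-8,8-diethoxy-5-methyloct-6-en-1-yl]triphenylphosphonium iodide; 3 (2E,4E)-2,4-dimethylhexa-2,4-dienal
Product: 15 (2E,4R,5S,8Z,10E,12E)-5-(tert-butyldimethylsilyloxy)-1,1-diethoxy-4,10,12-trimethyltetradeca-2,8,10,12-tetraene, via phosphorus ylide 14 (not isolated)
Conditions: NaN(SiMe3)2, THF, 0 °C; then 3, −78 °C → rt; Et3N-washed silica
Reagents that add atoms: none
Why: A lithium-free Wittig olefination of a non-stabilised ylide with an aldehyde runs under kinetic control and should give the Z alkene C4a=C4, while the two E alkenes of 3, the acetal and the silyl ether are inert to the conditions.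

Step 8
Reactants: 15 (2E,4R,5S,8Z,10E,12E)-5-(tert-butyldimethylsilyloxy)-1,1-diethoxy-4,10,12-trimethyltetradeca-2,8,10,12-tetraene
Product: 16 (2E,4R,5S,8Z,10E,12E)-5-(tert-butyldimethylsilyloxy)-4,10,12-trimethyltetradeca-2,8,10,12-tetraenal
Conditions: pyridinium p-toluenesulfonate (10 mol%), acetone–H2O, rt
Reagents that add atoms: water O
Why: Acid-catalysed hydrolysis of an allylic acetal is so much easier than that of a saturated one that a pyridinium salt in wet acetone suffices, conditions under which the silyl ether, the C8 stereocentre and the Z,E,E-triene should stay intact.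

Step 9
Reactants: 16 (2E,4R,5S,8Z,10E,12E)-5-(tert-butyldimethylsilyloxy)-4,10,12-trimethyltetradeca-2,8,10,12-tetraenal
Product: 19 (1S,2R,4aS,7S,8R,8aS)-2-[(2E)-but-2-en-2-yl]-7-(tert-butyldimethylsilyloxy)-3,8-dimethyl-1,2,4a,5,6,7,8,8a-octahydronaphthalene-1-carbaldehyde, via substrate iminium triflate 17 (not isolated), via cycloadduct iminium triflate 18 (not isolated)
Conditions: (2R,5R)-5-benzyl-2-tert-butyl-3-methylimidazolidin-4-one·CF3SO3H (20 mol%), MeCN–H2O 98:2, 0 °C → rt
Reagents that add atoms: none
Why: Enal 16 condenses with the imidazolidinone salt to the (E)-iminium ion 17, whose lowered LUMO lets the C8a=C1 alkene add suprafacially, in a concerted but asynchronous [4+2] step, across the s-cis diene C4a=C4–C3=C2, and hydrolysis of the adduct iminium ion 18 frees 19 and returns the amine. The closest known reaction type is the imidazolidinone-catalysed intramolecular Diels–Alder reaction of 2,8,10-trienals, taken together with the cis-selective cyclisation known for 1,7,9-decatrienes that carry a Z-diene. Ring A closes by the cycloaddition itself (six-membered, boat-like array, new bonds C1–C2 and C4a–C8a), and ring B closes in the same event as a six-membered carbocycle when the new C4a–C8a bond joins the two ends of the C5–C8 tether, which folds as a chair. C4a and C8a: the 8Z geometry holds C5 on the inside of the diene, from where a four-carbon tether can reach C8a only in the exo orientation, so the fusion can only be cis; C1: the 2E geometry keeps the activated formyl carbon trans to C8 and therefore endo, on the side of both fusion hydrogens; C2: the 10E geometry keeps the butenyl group outside and therefore cis to the endo substituent at C1. The one selectivity left open is the enal face relative to C8 and C7: the benzyl and tert-butyl groups of the (2R,5R) catalyst cover one face of 17 and leave free the face on which C4a sees C1, C8 and H at C8a in counterclockwise order, and the substrate asks for the same face, since that chair carries the C7 silyloxy group equatorial and the C8 methyl group anti to C1, while the other face would set the silyloxy group 1,3-diaxial to C1. The C3 methyl group, which clashes with C5 in the s-trans form, takes away the usual conformational penalty of a Z-diene, conjugation with the butenyl alkene raises the diene HOMO, ambient temperature keeps out the 1,5-hydrogen shift from C5, and the non-basic triflate counter-ion slows loss of the C8 proton from 17.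

Step 10
Reactants: 19 (1S,2R,4aS,7S,8R,8aS)-2-[(2E)-but-2-en-2-yl]-7-(tert-butyldimethylsilyloxy)-3,8-dimethyl-1,2,4a,5,6,7,8,8a-octahydronaphthalene-1-carbaldehyde; 20 triethyl (E)-4-phosphonocrotonate
Product: 22 ethyl (2E,4E)-5-[(1S,2R,4aS,7S,8R,8aR)-2-[(2E)-but-2-en-2-yl]-7-(tert-butyldimethylsilyloxy)-3,8-dimethyl-1,2,4a,5,6,7,8,8a-octahydronaphthalen-1-yl]penta-2,4-dienoate, via lithiated phosphonate 21 (not isolated)
Conditions: 20, LiN(SiMe3)2, THF, −78 °C; then 19, −78 → 0 °C
Reagents that add atoms: none
Why: The vinylogous Horner–Wadsworth–Emmons olefination is E-selective for the new alkene and keeps the E geometry of the crotonate, and the preformed, weakly basic stabilised anion should add to the aldehyde at low temperature faster than it can enolise it, so that C1 is kept.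

Step 11
Reactants: 22 ethyl (2E,4E)-5-[(1S,2R,4aS,7S,8R,8aR)-2-[(2E)-but-2-en-2-yl]-7-(tert-butyldimethylsilyloxy)-3,8-dimethyl-1,2,4a,5,6,7,8,8a-octahydronaphthalen-1-yl]penta-2,4-dienoate
Product: 23 ethyl (2E,4E)-5-[(1S,2R,4aS,7S,8R,8aR)-2-[(2E)-but-2-en-2-yl]-7-hydroxy-3,8-dimethyl-1,2,4a,5,6,7,8,8a-octahydronaphthalen-1-yl]penta-2,4-dienoate
Conditions: HF·pyridine, pyridine, THF, 0 °C → rt
Reagents that add atoms: none
Why: Fluoride-driven cleavage of the Si–O bond with buffered HF·pyridine takes place at silicon, so that C7 is retained, and the medium is neither basic enough for the ester nor acidic enough to move the ring or butenyl alkenes.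

Step 12
Reactants: 23 ethyl (2E,4E)-5-[(1S,2R,4aS,7S,8R,8aR)-2-[(2E)-but-2-en-2-yl]-7-hydroxy-3,8-dimethyl-1,2,4a,5,6,7,8,8a-octahydronaphthalen-1-yl]penta-2,4-dienoate
Product: 24 pyridinium salt of the C7 sulfate monoester of 23
Conditions: SO3·pyridine, pyridine, rt → 40 °C; concentrated and taken on
Reagents that add atoms: sulfur trioxide–pyridine complex [O-]S(=O)(=O)[n+]1ccccc1
Why: O-Sulfation of a secondary alcohol with the SO3·pyridine complex forms the S–O bond without breaking the C7–O bond, so configuration is retained, and no other nucleophilic group is present.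

Step 13
Reactants: 24 pyridinium salt of the C7 sulfate monoester of 23
Product: 26 (2E,4E)-5-[(1S,2R,4aS,7S,8R,8aR)-2-[(2E)-but-2-en-2-yl]-3,8-dimethyl-7-(sulfooxy)-1,2,4a,5,6,7,8,8a-octahydronaphthalen-1-yl]penta-2,4-dienoic acid (CNP0450810.2), via dilithium salt 25 (not isolated)
Conditions: LiOH, THF–H2O, rt; then 1 M HCl, 0 °C, to pH 2, extraction with n-BuOH–EtOAc
Reagents that add atoms: lithium hydroxide [Li+].[OH-]
Why: Saponification cleaves the ethyl ester while the anionic sulfate monoester resists hydroxide, and a short cold acidification then protonates both acid groups without solvolysis at C7.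

Compound list
1 | (E)-2-methylbut-2-enal | C/C=C(\C)C=O | starting material
2 | 2-(triphenyl-λ5-phosphanylidene)propanal | CC(C=O)=P(c1ccccc1)(c1ccccc1)c1ccccc1 | starting material
3 | (2E,4E)-2,4-dimethylhexa-2,4-dienal | O=C/C(C)=C/C(C)=C/C | intermediate
4 | methyl 4-chlorobutanoate | COC(=O)CCCCl | starting material
5 | 4-chlorobutanal | O=CCCCCl | intermediate
6 | (E)-crotylboronic acid pinacol ester | C/C=C/CB1OC(C)(C)C(C)(C)O1 | starting material
7 | pinacol borate of 8 (O–B bond at C7) | C=C[C@@H](C)[C@@H](OB1OC(C)(C)C(C)(C)O1)CCCCl | intermediate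
8 | (3R,4S)-7-chloro-3-methylhept-1-en-4-ol (anti) | C=C[C@@H](C)[C@@H](O)CCCCl | intermediate
9 | tert-butyl{[(3R,4S)-7-chloro-3-methylhept-1-en-4-yl]oxy}dimethylsilane | C=C[C@@H](C)[C@@H](O[Si](C)(C)C(C)(C)C)CCCCl | intermediate
10 | 3,3-diethoxyprop-1-ene | C=CC(OCC)OCC | starting material
11 | (2E,4R,5S)-5-(tert-butyldimethylsilyloxy)-8-chloro-1,1-diethoxy-4-methyloct-2-ene | CCOC(OCC)/C=C/[C@@H](C)[C@@H](O[Si](C)(C)C(C)(C)C)CCCCl | intermediate
12 | (2E,4R,5S)-5-(tert-butyldimethylsilyloxy)-1,1-diethoxy-8-iodo-4-methyloct-2-ene | CCOC(OCC)/C=C/[C@@H](C)[C@@H](O[Si](C)(C)C(C)(C)C)CCCI | intermediate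
13 | [(4S,5R,6E)-4-(tert-butyldimethylsilyloxy)-8,8-diethoxy-5-methyloct-6-en-1-yl]triphenylphosphonium iodide | CCOC(OCC)/C=C/[C@@H](C)[C@@H](O[Si](C)(C)C(C)(C)C)CCC[P+](c1ccccc1)(c1ccccc1)c1ccccc1.[I-] | intermediate
14 | ylide from 13 | CCOC(OCC)/C=C/[C@@H](C)[C@@H](O[Si](C)(C)C(C)(C)C)CCC=P(c1ccccc1)(c1ccccc1)c1ccccc1 | intermediate
15 | (2E,4R,5S,8Z,10E,12E)-5-(tert-butyldimethylsilyloxy)-1,1-diethoxy-4,10,12-trimethyltetradeca-2,8,10,12-tetraene | CCOC(OCC)/C=C/[C@@H](C)[C@@H](O[Si](C)(C)C(C)(C)C)CC/C=C\C(C)=C\C(C)=C\C | intermediate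
16 | (2E,4R,5S,8Z,10E,12E)-5-(tert-butyldimethylsilyloxy)-4,10,12-trimethyltetradeca-2,8,10,12-tetraenal (4,5-anti) | O=C/C=C/[C@@H](C)[C@@H](O[Si](C)(C)C(C)(C)C)CC/C=C\C(C)=C\C(C)=C\C | intermediate
17 | (E)-iminium triflate of 16 with (2R,5R)-5-benzyl-2-tert-butyl-3-methylimidazolidin-4-one | CN1C(=O)[C@@H](Cc2ccccc2)/[N+](=C\C=C\[C@@H](C)[C@@H](O[Si](C)(C)C(C)(C)C)CC/C=C\C(C)=C\C(C)=C\C)[C@H]1C(C)(C)C.[O-]S(=O)(=O)C(F)(F)F | intermediate
18 | iminium triflate of 19 with the same imidazolidinone | CN1C(=O)[C@@H](Cc2ccccc2)/[N+](=C\[C@@H]3[C@H](/C(C)=C/C)C(C)=C[C@H]4CC[C@H](O[Si](C)(C)C(C)(C)C)[C@H](C)[C@@H]34)[C@H]1C(C)(C)C.[O-]S(=O)(=O)C(F)(F)F | intermediate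
19 | (1S,2R,4aS,7S,8R,8aS)-2-[(2E)-but-2-en-2-yl]-7-(tert-butyldimethylsilyloxy)-3,8-dimethyl-1,2,4a,5,6,7,8,8a-octahydronaphthalene-1-carbaldehyde; cis-fused, with H4a, H8a, CHO, butenyl, OTBS and the C8 methyl group all on one face | C/C=C(\C)[C@@H]1C(C)=C[C@H]2CC[C@H](O[Si](C)(C)C(C)(C)C)[C@H](C)[C@H]2[C@@H]1C=O | intermediate
20 | triethyl (E)-4-phosphonocrotonate | CCOC(=O)/C=C/CP(=O)(OCC)OCC | starting material
21 | lithium salt of the carbanion of 20 | CCOC(=O)/C=C/[CH-]P(=O)(OCC)OCC.[Li+] | intermediate
22 | ethyl (2E,4E)-dienoate, C7 silyl ether (ring centres 1S,2R,4aS,7S,8R,8aR) | C/C=C(\C)[C@@H]1C(C)=C[C@H]2CC[C@H](O[Si](C)(C)C(C)(C)C)[C@H](C)[C@H]2[C@@H]1/C=C/C=C/C(=O)OCC | intermediate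
23 | ethyl (2E,4E)-dienoate, C7 alcohol | C/C=C(\C)[C@@H]1C(C)=C[C@H]2CC[C@H](O)[C@H](C)[C@H]2[C@@H]1/C=C/C=C/C(=O)OCC | intermediate
24 | ethyl (2E,4E)-dienoate, C7 sulfate, pyridinium salt | C/C=C(\C)[C@@H]1C(C)=C[C@H]2CC[C@H](OS(=O)(=O)[O-])[C@H](C)[C@H]2[C@@H]1/C=C/C=C/C(=O)OCC.c1cc[nH+]cc1 | intermediate
25 | dilithium carboxylate sulfate | C/C=C(\C)[C@@H]1C(C)=C[C@H]2CC[C@H](OS(=O)(=O)[O-])[C@H](C)[C@H]2[C@@H]1/C=C/C=C/C(=O)[O-].[Li+].[Li+] | intermediate
26 | CNP0450810.2, (2E,4E)-5-[(1S,2R,4aS,7S,8R,8aR)-2-[(2E)-but-2-en-2-yl]-3,8-dimethyl-7-(sulfooxy)-1,2,4a,5,6,7,8,8a-octahydronaphthalen-1-yl]penta-2,4-dienoic acid | C/C=C(\C)[C@@H]1C(C)=C[C@H]2CC[C@H](OS(=O)(=O)O)[C@H](C)[C@H]2[C@@H]1/C=C/C=C/C(=O)O | target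

Total step count: 13. Longest linear sequence: 12 steps (4 to 26, steps 2–13).

Steps most likely to fail

(a) Step 9.
- The hindered Z-diene may add so slowly that side processes of the iminium ion take over. These are loss of the C8 proton to a dienamine (epimerisation at C8, then expulsion of the silyloxy group), acid-induced drift of the 8Z alkene, and incomplete face control.
- The fallback sets out from 16 and comes back at 19. It replaces catalytic amine activation by a covalently bound auxiliary and a chelating Lewis acid.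
- Pinnick oxidation of 16 (NaClO2, NaH2PO4, 2-methylbut-2-ene, t-BuOH–H2O) gives the tetraenoic acid F1.
- Its pivalic mixed anhydride (pivaloyl chloride, Et3N) is coupled with (R)-4-benzyloxazolidin-2-one (LiCl) to the tetraenimide F2.
- Me2AlCl in CH2Cl2 at −30 °C converts F2 into a chelated, strongly activated dienophile. Its benzyl group covers the same face as the catalyst did, and the medium contains no base, so the cycloadduct imide F3 should form with the same four new centres.
- LiBH4 (Et2O, H2O) removes the auxiliary to give the primary alcohol F4, and Dess–Martin periodinane returns 19.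

(b) Step 7.
- Z selectivity may erode with the conjugated, α-branched aldehyde, or a proton may pass from the dienal methyl groups to the basic ylide. Any 8E isomer would cyclise faster and to other diastereomers.
- The fallback sets out from 3 and 12 and comes back at 15. It reverses the polarity of the union in a Julia–Kocienski-type olefination with an allylic 2-pyridyl sulfone, a pairing known to favour E,Z-dienes.
- NaBH4 (MeOH, 0 °C) reduces 3 to the dienol F5.
- A Mitsunobu reaction with pyridine-2-thiol (PPh3, diisopropyl azodicarboxylate) gives the pyridyl sulfide F6.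
- H2O2 with (NH4)6Mo7O24 in EtOH gives the pyridyl sulfone F7.
- Iodide 12, isolated this time (NaI, acetone), is taken by Kornblum oxidation (DMSO, NaHCO3, 90 °C) to the aldehyde F8.
- Deprotonation of F7 with KN(SiMe3)2 in toluene and addition of F8 gives 15.

(c) Step 10.
- The phosphonate anion may enolise the crowded aldehyde, with epimerisation at C1 to the trans C1/C2 arrangement. Addition next to the cis butenyl group may also be sluggish.
- The fallback sets out from 19 and comes back at 22. It builds the diene in two non-basic stages.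
- Takai olefination (CrCl2, CHI3, THF, 0 °C) gives the (E)-vinyl iodide F9.
- A Heck reaction of F9 with ethyl acrylate (Pd(OAc)2, Ag2CO3, DMF, rt → 50 °C) gives the (2E,4E)-dienoate 22.

Further compounds
F1 | step 9 | (2E,4R,5S,8Z,10E,12E)-5-(tert-butyldimethylsilyloxy)-4,10,12-trimethyltetradeca-2,8,10,12-tetraenoic acid | OC(=O)/C=C/[C@@H](C)[C@@H](O[Si](C)(C)C(C)(C)C)CC/C=C\C(C)=C\C(C)=C\C
F2 | step 9 | (R)-4-benzyl-3-acyloxazolidin-2-one of F1 | O=C1OC[C@@H](Cc2ccccc2)N1C(=O)/C=C/[C@@H](C)[C@@H](O[Si](C)(C)C(C)(C)C)CC/C=C\C(C)=C\C(C)=C\C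
F3 | step 9 | cis-fused octalin C1 carboximide (ring centres as in 19, (R)-4-benzyloxazolidin-2-one on the C1 carbonyl) | C/C=C(\C)[C@@H]1C(C)=C[C@H]2CC[C@H](O[Si](C)(C)C(C)(C)C)[C@H](C)[C@H]2[C@@H]1C(=O)N1[C@H](Cc2ccccc2)COC1=O
F4 | step 9 | C1 hydroxymethyl octalin (ring centres as in 19) | C/C=C(\C)[C@@H]1C(C)=C[C@H]2CC[C@H](O[Si](C)(C)C(C)(C)C)[C@H](C)[C@H]2[C@@H]1CO
F5 | step 7 | (2E,4E)-2,4-dimethylhexa-2,4-dien-1-ol | OC/C(C)=C/C(C)=C/C
F6 | step 7 | 2-{[(2E,4E)-2,4-dimethylhexa-2,4-dien-1-yl]sulfanyl}pyridine | C(/C(C)=C/C(C)=C/C)Sc1ccccn1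
F7 | step 7 | 2-{[(2E,4E)-2,4-dimethylhexa-2,4-dien-1-yl]sulfonyl}pyridine | O=S(=O)(C/C(C)=C/C(C)=C/C)c1ccccn1
F8 | step 7 | (4S,5R,6E)-4-(tert-butyldimethylsilyloxy)-8,8-diethoxy-5-methyloct-6-enal | CCOC(OCC)/C=C/[C@@H](C)[C@@H](O[Si](C)(C)C(C)(C)C)CCC=O
F9 | step 10 | C1 (E)-2-iodoethenyl octalin (ring centres as in 19) | C/C=C(\C)[C@@H]1C(C)=C[C@H]2CC[C@H](O[Si](C)(C)C(C)(C)C)[C@H](C)[C@H]2[C@@H]1/C=C/I
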